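Which flask keeps the larger share of target among target, isomer of the product and side product, the cold one or the warm one, and by how much?

| flask | starting material | reagent | protic impurity | temperature | time |
|---|---|---|---|---|---|
| birch | 0.016 M | 1.05 equiv | 4.80 mM | 10 °C | 8.0 s |
| elm | 0.016 M | 1.05 equiv | 4.80 mM | 35 °C | 8.0 s |

    starting material + reagent → intermediate + by-product (k1 = 1.5 M⁻¹ s⁻¹, Ea1 = 46.0 kJ mol⁻¹)
    intermediate ⇌ target (K2 = 0.58, k2 = 1.2 s⁻¹, Ea2 = 84.0 kJ mol⁻¹, ΔH2 = 13.0 kJ mol⁻¹)
    intermediate ⇌ isomer of the product (K3 = 170, k3 = 0.056 s⁻¹, Ea3 = 86.0 kJ mol⁻¹, ΔH3 = −90.0 kJ mol⁻¹)
    intermediate → side product (k4 = 0.030 s⁻¹, Ea4 = 83.0 kJ mol⁻¹)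
    starting material + protic impurity → quenched substrate (k5 = 140 M⁻¹ s⁻¹, Ea5 = 50.0 kJ mol⁻¹)
    (constants at 35 °C)

- at 35 °C the constants are as listed, elsewhere as the activation energies and enthalpies make them

- the best flask by share of target in all that became target or isomer of the product or side product; "all alike" if 1.5 percentage points covers them all (birch / elm / all alike)
- share of target in all that became target or isomer of the product or side product, birch
- share of target in all that became target or isomer of the product or side product, elm

I follow the material that has passed the first step and count each amount as a fraction of that fed material, so the size of the feed cancels from the share. I take the feed as steady, which is rough: the protic impurity can remove 30.0% of the charged starting material. My small table gives, for each flask, the forward constant to target, the equilibrium constant K of that step, the summed constant of the drains to isomer and side product, the relaxation count n (forward plus back constant, times the time), the fraction p standing as target, and the fraction d drained.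

birch: 0.0664 s⁻¹; 0.371; 0.00461 s⁻¹; 1.96; 0.152; 0.0163

elm: 1.2 s⁻¹; 0.580; 0.0860 s⁻¹; 26.2; 0.353; 0.227

I get p, leaving the drains out of it, as the equilibrium fraction K/(1+K) times 1 − (1 − exp(−n))/n, the part of the feed that has had time to relax. I get d as the drain constant times the time times the mean fraction of the pool standing as intermediate. Reading the count column, elm relaxes far oftener than birch, so elm's target stands close to its equilibrium fraction, whereas birch's lags behind its own. Reading the last two columns, birch's drained fraction is far smaller than elm's, and this outweighs the lag. The steady-feed share, p/(p+d), is my carried quantity: 90.3% for birch and 60.9% for elm, so I commit to birch.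

The forecast names birch, with 90% (87% to 92%) for birch and 57% (53% to 60%) for elm, on the ground that “At 35 °C that step equilibrates within a fraction of a second”. My elm share stands above its range.

The flasks give 90.2% for birch and 57.6% for elm, so birch leads and the forecast holds, while my steady-feed share for elm stands 3.3 percentage points above the flask's; with all amounts held, elm's share moves 5 points at 6.51 s or 9.69 s, either of which would leave the forecast's range. At 8.00 s, elm holds target over intermediate at 0.558 against its constant 0.580, while birch holds 0.189 against my 0.371.

For a flask like birch at 25 °C, the row reads 0.400 s⁻¹; 0.489; 0.0283 s⁻¹; 9.73; 0.295; 0.0828, and the steady-feed share is 78.1%. That flask gives 76.9%.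

The numbers are made up; the rest is arithmetic.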